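Readings and results were generated by integration with constants of no real substance; the scatter is artificial.

**Sunday's leftover.** Sunday's flask held 0.093 M of substrate and 0.060 M of partner, more substrate than partner. On the proposed steps each substrate that reacts takes one partner, so at least 0.0330 M of substrate stays unreacted there, and partner is the limiting reagent.

| flask | substrate | partner | remark | time |
|---|---|---|---|---|
| Wednesday's | 0.093 M | 0.121 M | run made earlier |  |
| Saturday's | 0.046 M | 0.121 M | run made earlier |  |
| Tuesday's | 0.070 M | 0.121 M | run made earlier |  |
| Sunday's | 0.093 M | 0.060 M | run made earlier |  |
| autumn | 0.093 M | 0.121 M | one stirred flow tank at steady state, fed with the mixture as stated, mean residence time 6.0 d |  |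
| winter | 0.093 M | 0.121 M | one stirred flow tank at steady state, fed with the mixture as stated, mean residence time 60.0 d |  |
| spring | 0.093 M | 0.121 M (fed, over 4.80 d) | a stirred flask in which partner is dosed at a steady rate over 4.80 d without added volume, worked up at 6.0 d | 6.0 d |
| midnight | 0.093 M | 0.121 M | everything together in a closed stirred flask, run for 6.0 d | 6.0 d |

- Wednesday's (time / d: bis adduct / %): 0.500: 41; 0.833: 50; 1.25: 50; 2.00: 49; 4.00: 51; 6.00: 45
- Saturday's (time / d: bis adduct / %): 0.625: 63; 1.04: 72; 1.67: 75; 2.50: 73; 4.00: 69; 8.00: 62
- Tuesday's (time / d: bis adduct / %): 1.25: 67; 2.50: 68; 4.00: 71; 5.00: 66; 6.00: 66; 8.00: 63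
- Sunday's (time / d: bis adduct / %): 1.25: 20; 3.00: 21; 4.00: 16; 6.00: 19; 8.00: 16

(scatter of a reading: 2 percentage points)

- the stated concentrations are those of everything mixed, before any reaction; amounts are the same in each set-up
- steps that have been proposed: substrate + partner -> single product; partner + single product -> bis adduct; partner + bis adduct <-> triple product; bis adduct <-> isomer of the product
- the feed brings no volume worth counting
- the earlier runs were made in a closed, stirred flask

- the set-up with the highest amount of bis adduct at the outlet or at the end, in percent of the substrate put in ("none" if the first two lie within 2 percentage points) (autumn / winter / spring / midnight / none)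
- amount of bis adduct at the outlet or at the end, in percent of the substrate put in, autumn
- amount of bis adduct at the outlet or at the end, in percent of the substrate put in, winter
- amount of bis adduct at the outlet or at the end, in percent of the substrate put in, spring
- amount of bis adduct at the outlet or at the end, in percent of the substrate put in, midnight

**The ceiling.** Follow one substrate molecule: it takes one partner to become single product and a second to become bis adduct. We therefore define the partner ceiling C, the bis adduct that the partner can pay for at two partners each: partner concentration divided by two, then by substrate concentration, in percent of the substrate. The four new set-ups share Wednesday's charge, so for them C = 65.1%, below the 100% that the substrate allows. Sunday's best reading, 21%, stands under its own ceiling of 32.3%.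

**Next run.** Wednesday's best reading is 51%, at 4.00 d, which is 78.3% of C, and its last is 45%, at 6.00 d. Changing the vessel leaves C as it is, so we keep the charge and compare vessels by their share of C. Our own reckoning puts midnight, a repeat of Wednesday's flask, near that last reading and spring near the best one, so spring is the flask we would run next.

**The forecast.** It chooses spring: 50% there, 46% at midnight, 41% in autumn and 27% in winter. For spring it argues that “the adduct is younger”.

**The result.**

    substrate + partner → single product (k = 2.50 L mol⁻¹ h⁻¹)
    partner + single product → bis adduct (k = 6.80 L mol⁻¹ h⁻¹)
    partner + bis adduct ⇌ triple product (K = 9.10 L mol⁻¹, k = 1.00 L mol⁻¹ h⁻¹)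
    bis adduct ⇌ isomer of the product (K = 0.540, k = 0.00290 h⁻¹)

The highest set-up is spring, which comes first with 48.6%, against 44.2% at midnight, 43.6% in autumn and 40.3% in winter, so the forecast's winter lies 13 percentage points low. The winter tank holds 6.31 × 10⁻⁴ M of partner, hardly any of the 0.121 M charged. Against C, spring reaches 74.7% and winter 61.9%. Now change the partner in spring to 0.131 M: the ceiling becomes 70.4%, a shift of 5.3 points, and the amount of bis adduct at the end of that flask has moved by 5 points.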